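0.388 M of Q is the charge at which, by my reading of the midnight run, G stands at half of its charge after 2.5 min; I call it the turning charge. In the candidate steps, Q adds to G to give X, to X to give D and to D to give J, and it also passes to and from Z.

| setting | spring | autumn | midnight | zeta | alpha | beta | epsilon |
|---|---|---|---|---|---|---|---|
| G | 0.10 M | 0.10 M | 0.10 M | 0.10 M | 0.10 M | 0.10 M | 0.10 M |
| Q | 0.22 M | 0.55 M | 1.3 M | 0.200 M | 0.400 M | 0.800 M | 1.50 M |
| remark | run made earlier | run made earlier | run made earlier |  |  |  |  |
| time |  |  |  | 2.5 min | 2.5 min | 2.5 min | 2.5 min |

| run | time / s | X / % | G / % |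
|---|---|---|---|
| spring | 10.0 | 2 | 99 |
| spring | 15.0 | 5 | 94 |
| spring | 30.0 | 8 | 90 |
| spring | 80.0 | 17 | 81 |
| autumn | 20.0 | 12 | 87 |
| autumn | 40.0 | 19 | 77 |
| autumn | 60.0 | 22 | 66 |
| autumn | 80.0 | 25 | 59 |
| midnight | 10.0 | 14 | 84 |
| midnight | 15.0 | 20 | 77 |
| midnight | 30.0 | 22 | 59 |
| midnight | 80.0 | 21 | 29 |

(standard deviation of a reading: 1.5 percentage points)

- amount of X at the end, in percent of the G charged for zeta, alpha, beta, epsilon, in this order
- the shape of the row from first to last (hardly changes / rises all the way / falls all the way / falls, then rises / rises, then falls)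

- the analysis behind the earlier runs scatters by 1.5 percentage points, standard deviation
- candidate steps: G + Q -> X; Q + X -> D; Q + D -> J; Q <-> Z
- "hardly changes" means that all values lie within two and a half points (for a concentration: within two and a half percent of the largest)

I start from the balance of G, the smaller charge, 0.10 M against at least 0.200 M: what has left G stands in X, D or J, so X is one share of that loss. I treat the loss as pseudo-first-order in G, with ln(G charged / G left) growing as [Q] times time. The same reckoning gives 0.385 M from the autumn run and 0.386 M from the spring run. The X readings suit a selectivity factor near 2, second step against first, and then X = G·(1 − G) in fractions of the charge. That gives 20.6% against the 21% read at midnight after 80.0 s. So in this reckoning X tops out at a quarter of the charge, where G stands at half.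

Now I turn the question round. By my reckoning, to keep rising from first to last, the row needs the turning charge to reach epsilon's charge, but epsilon's 1.50 M is higher than the turning charge, at 3.87 times it. To keep falling, it needs zeta's charge above the turning charge, but 0.200 M lies under it. At 2.5 min, in this reckoning, G left halves for each turning charge of Q in the flask, so I reckon G at 70.0%, 49.0%, 24.0% and 6.87%. X then comes to 21.0%, 25.0%, 18.2% and 6.40%.

The forecast gives 20%, 25%, 20% and 8%, standing above my last two, with the shape rises, then falls: “So X passes through a maximum near 0.4 M.”

The flask gives 21.2%, 26.1%, 20.4% and 7.67%: rises, then falls.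

    G + Q → X (k = 0.0140 L mol⁻¹ s⁻¹)
    Q + X → D (k = 0.0260 L mol⁻¹ s⁻¹)
    Q + D → J (k = 0.0110 L mol⁻¹ s⁻¹)
    Q ⇌ Z (K = 0.180, k = 0.00200 s⁻¹)

Alpha, charged at 0.400 M, ends with G at 50.2%, half of its charge, and X at 26.1%. I put the turning charge to use once more on epsilon at 1.25 min. Scaled by [Q] times time, it gives G 26.2% and X 19.3%. Epsilon held G 24.5% and X 20.0% at that time.

(The earlier runs and the new flask are calculated with constants of no real substance; scatter was added.)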